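(The earlier runs and the new flask stem from a simulated flask on assumed constants.)

The starting complex takes up incoming ligand and gives the complex with one exchanged, then the complex with two exchanged.

- ash: starting complex 0.20 M; incoming ligand 0.10 M; run made earlier
- flask: starting complex 0.10 M; incoming ligand 0.100 M; time 8.0 d

ash run (percent of the starting complex charged)

| time / d | complex with one exchanged / % | complex with two exchanged / % | starting complex / % |
|---|---|---|---|
| 0.208 | 27.9 | 3.6 | 67.1 |
| 0.333 | 32.5 | 4.1 | 61.7 |
| 0.417 | 35.1 | 2.8 | 60.4 |
| 0.625 | 36.1 | 3.7 | 58.2 |
| 1.04 | 38.7 | 2.7 | 55.9 |
| 1.67 | 41.6 | 2.3 | 55.3 |
| 2.50 | 43.3 | 1.5 | 53.6 |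

(readings scatter by 0.5 percentage points)



- equivalents of incoming ligand to starting complex, everything else as given, that leave most complex with one exchanged at 8.0 d
- the amount of complex with one exchanged then, in percent of the starting complex charged
- the amount of complex with one exchanged with the amounts as given

The ash run holds 0.500 equivalents of incoming ligand. At its last reading, 2.50 d, the bound share of the ligand charge, counting the complex with two exchanged twice, is 92.6%. So uptake has nearly stalled, but the complex with two exchanged is falling while the complex with one exchanged grows, so a second balance is needed.

Two exchanged times starting complex, over one exchanged squared, all as fractions of the charge, is 0.0429. This is the swap quotient, a disproportionation quotient, and it holds no free ligand. It is a reading, and it was 0.101 at 1.04 d, so it reads as still falling. Each reading also carries 0.5 percentage points.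

Take the flask as finished at 8.0 d, with both values held. At 1.00 equivalents, the balances give 70.1% of the complex with one exchanged. At the forecast's equivalents they give 65.9%, which is less. So this reckoning puts the optimum lower than the forecast does.

The forecast gives 68% as charged and 72% at 1.3 equiv: “This fits reversible exchange, with released ligand pushing back.”

The flask gives 68.6% as charged and 69.1% at 1.09 equiv, fewer equivalents than forecast.

    complex with one exchanged + incoming ligand ⇌ leaving ligand + complex with two exchanged (K = 1.49, k = 0.0229 /M/min)
    complex with two exchanged ⇌ isomer of the product (K = 0.780, k = 0.00519 /min)
    starting complex + incoming ligand ⇌ leaving ligand + complex with one exchanged (K = 53.8, k = 0.0277 /M/min)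

A neighbouring flask charges 0.25 M of starting complex, which makes 0.400 equivalents. The swap quotient and bound share give 35.4% of the complex with one exchanged, and the neighbouring flask holds 37.3%. Incoming ligand is its limiting reagent, with 1.1% of its charge left against the 7.40% assumed. Starting complex ends above the complex with one exchanged in the neighbouring flask, at 61.6%.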